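## Structural features

The target is an isoflavan quinone. A 6,7-dimethoxychroman (benzene ring A fused through C4a and C8a to the pyran ring C, O1–C2–C3–C4) carries at C3 a 2,3-dimethoxy-1,4-benzoquinone (ring B: C1' bonded to C3, carbonyls at C2' and C5', methoxy groups at C3' and C4', the only C–H at C6'). C3 is the single stereocentre (S). It lies between two methylene groups, C2 and C4, so no neighbouring stereocentre or functional group can relay chirality to it and an external chiral agent must set it. The quinone is the fragile part: it is reducible, electrophilic and base-sensitive, and it acidifies the C3–H, which could be lost through a quinone-methide tautomer with racemisation, so it has to be made last and near neutrality. Ring A is a 1,2,4-trioxygenated benzene that strong one-electron oxidants would also turn into a quinone, so the last oxidation must tell a free phenol in ring B from the aryl ethers of ring A. The real difficulty is therefore the absolute configuration of an isolated benzylic centre, together with the ring-B pattern, which corresponds to a phenol with OH at C5' (a 3-hydroxy-4,5-dimethoxyphenyl group in ordinary numbering) whose free para position C2' becomes the second carbonyl. The key step uses the way ring C hangs on ring A: O1 on C8a and C4 on C4a form the atom pattern of an o-quinone methide (O1=C8a–C4a=C4, a 1-oxadiene), activated by the 7-methoxy group para to C4a. C2–C3 is a two-carbon unit that can carry ring B and a removable donor at C2, so forming O1–C2 and C3–C4 together closes ring C and creates C3.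

## Logic of the disconnections

**15 to 14.** The carbonyl oxygen at C2' is removed and the C5' carbonyl is returned to a phenol. The quinone would not survive hydride, hydrogenation, Lewis acid or base, and it labilises C3–H. The gain is that ring B travels as a robust phenol. The forward oxidation must be para-selective and must leave ring A and C3–H alone.

**14 to 13.** The O–CH2Ph bond on ring B is cut. A free phenol would capture the isocyanate 9 and would compete as a nucleophile for 11. The gain is a mask that endures base, heat, Brønsted acid and cold Lewis acid. The forward cleavage must not touch the chroman, and hydrogenolysis meets this because 13 has no other benzylic C–O bond.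

**13 to 12.** The C2–H bond is traced back to a C2–N bond. A nitrogen donor at C2 makes the carbon bearing ring B nucleophilic and supplies the N–H through which a chiral acid can bind. The gain is that ring C becomes a cycloadduct. Forward, hydride must replace nitrogen through the ring oxocarbenium ion without opening O1–C2 and without removing the C3 proton. A benzyl carbamate is chosen because it is stable to the Lewis acid and leaves as a neutral amide; a tert-butyl carbamate would be cleaved first and the free aminal would collapse.

**12 to 2 and 10 (through 11).** C3–C4 and O1–C2 are cut together. This removes ring C and both stereocentres at once and leaves two achiral aromatic building blocks of similar size. The forward step must control the face of 10 at the carbon that becomes C3, and 11 must be intercepted before it self-condenses.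

**10 to 7 (through 9 and 8).** The alkenyl C–N bond is traced to an alkenyl C–CO2H bond, and the carbamate C–O bond to addition of an alcohol to 9. (E)-Cinnamic acids are easily obtained geometrically pure, and the rearrangement moves the alkenyl group to nitrogen with the double-bond geometry intact. The forward step needs clean trapping of 9 and an isolation free of aqueous acid.

**7 to 4 and 5 (through 6).** The Cα=Cβ double bond is cut. This reduces the three-carbon side chain to an aryl aldehyde and a two-carbon acid. The forward condensation must give the E acid, which the decarboxylative pathway ensures.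

**4 to 3.** The O–benzyl bond is cut, leading back to a commercial hydroxy aldehyde. The forward alkylation has only one acidic site to address.

**2 to 1.** The benzylic C–H bond is traced to the aldehyde. The forward reduction must be followed by a neutral work-up, because 2 ionises easily.

## Other disconnections considered

**Alternative 1:** The cut is the C3–C1' bond between ring C and ring B, with a temporary C4–O bond to the ring-B oxygen at C2'.
- Forward key step: 6,7-dimethoxy-2H-chromene A1 would add through C3 to an unsubstituted carbon of 2,3-dimethoxy-1,4-benzoquinone A2 held on TiCl2(O-i-Pr)2 modified by a TADDOL diol (tetravalent titanium). The quinone oxygen next to the new bond would then capture the benzylic cation at C4 and give (6aS,11aS)-8-hydroxy-2,3,9,10-tetramethoxypterocarpan A3, cis-fused, whose C6a is C3 of the target. Hydrogenolysis of the benzylic C11a–O bond and mild oxidation would lead from A3 to 15.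
- In favour: it is the most convergent cut. Ring B arrives with all four oxygen atoms in place, no protecting group is needed, and A2 is symmetrical, so its two free carbons are equivalent. A1 should be reachable from 1 in one or two operations. On step economy (about five steps in all) it is better than the chosen plan, and removing its sacrificial bond by hydrogenolysis is probably more routine than the ionic reduction at C2 needed here.
- Against: the chiral titanium reagent is normally needed in full equivalents. Formal [3+2] addition competes with [2+2] cyclobutane formation and with hydride abstraction from C2 of A1 by the quinone. The electron-rich chromene can oligomerise on the Lewis acid. The facial bias of such titanium–diol complexes changes strongly with the alkene, so sense and level of induction at C6a would have to be found empirically.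
- Comparison: in structure the plans are equal, since each creates C3 in the key step beside a second centre that is erased afterwards. In mechanism both are asynchronous polar additions of an electron-rich alkene to an acid-activated quinonoid acceptor with the roles of rings A and B exchanged. The chosen plan uses a substoichiometric chiral Brønsted acid with a two-point hydrogen-bond model, which makes the face selection easier to rationalise. In step count the alternative is ahead.

**Alternative 2:** The cut dismantles ring A itself: C5–C6, C4a–C8a and C8–C8a.
- Forward key step: the Fischer carbene complex pentacarbonyl[methoxy(1-methoxyethenyl)carbene]chromium A4 (zerovalent chromium) would undergo Dötz benzannulation with the terminal alkyne tert-butyl({(2S)-2-[3,4-dimethoxy-5-(methoxymethoxy)phenyl]pent-4-yn-1-yl}oxy)dimethylsilane A5 and one CO ligand. After decomplexation this would give the phenol 2-{(2S)-3-[(tert-butyldimethylsilyl)oxy]-2-[3,4-dimethoxy-5-(methoxymethoxy)phenyl]propyl}-4,5-dimethoxyphenol A6, with the hydroxyl at the future C8a and the methoxy groups at C6 and C7. Desilylation, Mitsunobu closure of O1–C2, acetal cleavage to 14 and the same final oxidation would follow.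
- In favour: the regiochemistry of the benzannulation with a terminal alkyne is dependable, because the substituted alkyne carbon ends up next to the new hydroxyl. The stereocentre is set earlier by well-tried auxiliary alkylation and is not touched by the annulation, so the absolute configuration is more secure than in the chosen plan; on this point the alternative is better.
- Against: the key step builds an achiral benzene ring that the chosen plan obtains ready-made in 1, and it does nothing for C3. It needs stoichiometric chromium, an α-alkoxyalkenyl carbene complex of limited stability, and careful decomplexation of an electron-rich hydroquinone monoether. Making A5 alone would take about as many steps as the whole chosen route.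
- Comparison: the end games are equal (liberation of 14, then para-oxidation). Structurally the alternative spends its most elaborate step on the least demanding part of the molecule, whereas the chosen plan spends it on the ring that holds the stereocentre. Mechanistically it exchanges an organocatalytic polar cycloaddition for a metal-templated carbene–alkyne–CO assembly. In step count (well above twelve) it is clearly worse.

**Alternative 3:** The cut is O1–C2 together with the C3–H bond.
- Forward key step: the achiral allylphenol 2-{2-[3,4-dimethoxy-5-(methoxymethoxy)phenyl]prop-2-en-1-yl}-4,5-dimethoxyphenol A7 would be oxidised by an excited acridinium photocatalyst to the alkene radical cation. The phenol oxygen would add to the terminal carbon (anti-Markovnikov, 6-endo), and a chiral thiol would transfer hydrogen to the tertiary benzylic radical at C3. This would give (3S)-3-[3,4-dimethoxy-5-(methoxymethoxy)phenyl]-6,7-dimethoxy-3,4-dihydro-2H-chromene A8. Acetal cleavage to 14 and oxidation would finish the synthesis.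
- In favour: the substrate is achiral and short to make. Ring C forms directly at the right oxidation level with no handle to excise and no by-product, so the alternative is better in atom and redox economy and at least equal in step count (about seven steps). The racemic cyclisation with an achiral thiol is an established reaction type.
- Against: the stereo-determining event is hydrogen-atom transfer to a planar radical whose two ring neighbours are both CH2 groups. No general enantioselective thiol catalyst exists for this, so the central step would require a catalyst to be invented. Ring A and the phenol are also oxidised more easily than the 1,1-disubstituted alkene, so the photocatalyst may react at the wrong site.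
- Comparison: structurally both plans close ring C and set C3 in one step, which is equal. Mechanistically the chosen plan sets C3 in a closed-shell C–C bond formation inside a hydrogen-bonded assembly, a mode of induction with direct analogy, while the alternative must control an open-shell hydrogen transfer without such analogy. The end games are equal.

Key step: step 5

Assumption: the (R)-configured phosphoric acid is taken to favour the 3S adduct by analogy with related enecarbamate additions; if the opposite sense is induced, the equally available (S)-acid is used with no other change to the route.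

## Route

Step 1
Reactants: 1 2-hydroxy-4,5-dimethoxybenzaldehyde
Product: 2 2-(hydroxymethyl)-4,5-dimethoxyphenol
Conditions: NaBH4, MeOH, 0 °C; sat. aq. NH4Cl work-up
Reagents that add atoms: none
Why: Borohydride reduction of an aryl aldehyde to the benzylic alcohol; the phenol is not affected, and the neutral work-up avoids premature ionisation of the electron-rich salicyl alcohol, which is used fresh.

Step 2
Reactants: 3 3-hydroxy-4,5-dimethoxybenzaldehyde
Product: 4 3-(benzyloxy)-4,5-dimethoxybenzaldehyde
Conditions: BnBr, K2CO3, DMF, rt
Reagents that add atoms: benzyl bromide, BrCc1ccccc1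
Why: Williamson ether synthesis on the only acidic site; the benzyl ether should survive hot pyridine, the rearrangement, the phosphoric acid and cold BF3·OEt2, and it is removed later by hydrogenolysis.

Step 3
Reactants: 4 3-(benzyloxy)-4,5-dimethoxybenzaldehyde; 5 malonic acid
Product: 7 (E)-3-[3-(benzyloxy)-4,5-dimethoxyphenyl]prop-2-enoic acid, via arylidenemalonic acid 6 (not isolated)
Conditions: pyridine, piperidine (cat.), 90 °C → reflux; then aq. HCl
Reagents that add atoms: none
Why: Knoevenagel–Doebner condensation: the amine-mediated condensation gives diacid 6, which decarboxylates in hot pyridine to the thermodynamically preferred (E)-cinnamic acid.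

Step 4
Reactants: 7 (E)-3-[3-(benzyloxy)-4,5-dimethoxyphenyl]prop-2-enoic acid
Product: 10 benzyl N-[(E)-2-(3-benzyloxy-4,5-dimethoxyphenyl)ethenyl]carbamate, via acyl azide 8 (not isolated), via alkenyl isocyanate 9 (not isolated)
Conditions: DPPA, Et3N, PhMe, 0 °C → rt; then 85 °C; then BnOH, 85 °C; chromatography on Et3N-deactivated silica
Reagents that add atoms: diphenylphosphoryl azide, [N-]=[N+]=NP(=O)(Oc1ccccc1)Oc1ccccc1; benzyl alcohol, OCc1ccccc1
Why: Curtius rearrangement: acyl azide 8 loses N2 with concerted 1,2-shift of the alkenyl group, which keeps the E geometry, and isocyanate 9 adds benzyl alcohol to give the secondary enecarbamate whose free N–H is needed in the next step.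

Step 5
Reactants: 2 2-(hydroxymethyl)-4,5-dimethoxyphenol; 10 benzyl N-[(E)-2-(3-benzyloxy-4,5-dimethoxyphenyl)ethenyl]carbamate
Product: 12 benzyl N-[(2R,3S)-3-[3-(benzyloxy)-4,5-dimethoxyphenyl]-6,7-dimethoxy-3,4-dihydro-2H-chromen-2-yl]carbamate, via o-quinone methide 11 (not isolated)
Conditions: (R)-TRIP (10 mol %), 5 Å MS, CHCl3, 0 °C → rt; 2 added slowly to 10 (1.3 equiv)
Reagents that add atoms: none
Why: The phosphoric acid protonates the benzylic hydroxyl of 2 and water is lost to give o-quinone methide 11, whose formation is eased by the methoxy group para to the methide-bearing carbon (the later 7-OMe). 11 is an electron-poor 1-oxadiene and 10 an electron-rich dienophile, so they should combine in an inverse-electron-demand hetero-Diels–Alder reaction; the closest known reaction type is the chiral phosphoric acid-catalysed [4+2] cycloaddition of in situ o-quinone methides with enamides and enecarbamates. Bond formation is asynchronous: the enecarbamate carbon bearing ring B (β to nitrogen) attacks the methide CH2 to form C3–C4, and the phenolic oxygen then closes on the developing N-acyliminium carbon to form O1–C2. The pyran ring is thus closed by [4+2] cycloaddition; if the process is stepwise, the second bond forms by 6-exo-trig attack of the phenoxide on the iminium carbon within the phosphate ion pair. C3 is controlled by the catalyst: the P=O oxygen accepts a hydrogen bond from the carbamate N–H and the P–OH donates to the methide oxygen, so the CH2 terminus reaches one face of the enecarbamate inside the pocket of the 3,3'-aryl groups. C2 is controlled by the substrate, because suprafacial addition to the (E)-alkene places nitrogen trans to ring B; C2 later becomes CH2, so any leakage there is harmless. The step needs enantiofacial selectivity at C3, regioselectivity and chemoselectivity over self-condensation of 11; these are secured by the free N–H of the secondary carbamate, by the enamide polarity of 10, and by slow addition of 2 to an excess of 10 over molecular sieves.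

Step 6
Reactants: 12 benzyl N-[(2R,3S)-3-[3-(benzyloxy)-4,5-dimethoxyphenyl]-6,7-dimethoxy-3,4-dihydro-2H-chromen-2-yl]carbamate
Product: 13 (3S)-3-[3-(benzyloxy)-4,5-dimethoxyphenyl]-6,7-dimethoxy-3,4-dihydro-2H-chromene
Conditions: Et3SiH (10 equiv), BF3·OEt2 (2 equiv), CH2Cl2, −78 → −30 °C; aq. NaHCO3
Reagents that add atoms: none
Why: Ionic hydrogenation of a cyclic N,O-acetal: BF3 binds the carbamate carbonyl, the C2–N bond ionises to the ring oxocarbenium ion stabilised by O1, and the silane delivers hydride to C2. C3 is not a reacting centre, and low temperature with a large excess of silane should outpace loss of the C3 proton.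

Step 7
Reactants: 13 (3S)-3-[3-(benzyloxy)-4,5-dimethoxyphenyl]-6,7-dimethoxy-3,4-dihydro-2H-chromene
Product: 14 5-[(3S)-6,7-dimethoxy-3,4-dihydro-2H-chromen-3-yl]-2,3-dimethoxyphenol
Conditions: H2 (1 atm), 10 % Pd/C, EtOAc–MeOH, rt
Reagents that add atoms: none
Why: Hydrogenolysis of an aryl benzyl ether over palladium on carbon; 13 has no other benzylic C–O bond, so the chroman and C3 are untouched.

Step 8
Reactants: 14 5-[(3S)-6,7-dimethoxy-3,4-dihydro-2H-chromen-3-yl]-2,3-dimethoxyphenol
Product: 15 5-[(3S)-6,7-dimethoxy-3,4-dihydro-2H-chromen-3-yl]-2,3-dimethoxycyclohexa-2,5-diene-1,4-dione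
Conditions: Fremy's salt (KSO3)2NO (2.5 equiv), KH2PO4 buffer (pH 6), H2O–acetone, 0 °C → rt
Reagents that add atoms: potassium nitrosodisulfonate, [K+].[K+].[O]N(S(=O)(=O)[O-])S(=O)(=O)[O-]
Why: Teuber oxidation: one equivalent of the nitroxyl radical removes the phenolic hydrogen, a second couples at the free para carbon C2', and collapse gives the para-quinone with the oxygen coming from the reagent. Ring A has no free hydroxyl and is inert, and the buffered medium protects the C3–H of the product.

## Compound list

1 | 2-hydroxy-4,5-dimethoxybenzaldehyde | COc1cc(O)c(C=O)cc1OC | starting material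
2 | 2-(hydroxymethyl)-4,5-dimethoxyphenol | COc1cc(O)c(CO)cc1OC | intermediate
3 | 3-hydroxy-4,5-dimethoxybenzaldehyde | COc1cc(C=O)cc(O)c1OC | starting material
4 | 3-(benzyloxy)-4,5-dimethoxybenzaldehyde | COc1cc(C=O)cc(OCc2ccccc2)c1OC | intermediate
5 | malonic acid | OC(=O)CC(O)=O | starting material
6 | 2-{[3-(benzyloxy)-4,5-dimethoxyphenyl]methylidene}propanedioic acid | COc1cc(C=C(C(O)=O)C(O)=O)cc(OCc2ccccc2)c1OC | intermediate
7 | (E)-3-[3-(benzyloxy)-4,5-dimethoxyphenyl]prop-2-enoic acid | COc1cc(/C=C/C(O)=O)cc(OCc2ccccc2)c1OC | intermediate
8 | (E)-3-[3-(benzyloxy)-4,5-dimethoxyphenyl]prop-2-enoyl azide | COc1cc(/C=C/C(=O)N=[N+]=[N-])cc(OCc2ccccc2)c1OC | intermediate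
9 | 1-(benzyloxy)-5-[(E)-2-isocyanatoethenyl]-2,3-dimethoxybenzene | COc1cc(/C=C/N=C=O)cc(OCc2ccccc2)c1OC | intermediate
10 | benzyl N-[(E)-2-(3-benzyloxy-4,5-dimethoxyphenyl)ethenyl]carbamate | COc1cc(/C=C/NC(=O)OCc2ccccc2)cc(OCc2ccccc2)c1OC | intermediate
11 | 3,4-dimethoxy-6-methylidenecyclohexa-2,4-dien-1-one | C=C1C=C(OC)C(OC)=CC1=O | intermediate
12 | benzyl N-[(2R,3S)-3-[3-(benzyloxy)-4,5-dimethoxyphenyl]-6,7-dimethoxy-3,4-dihydro-2H-chromen-2-yl]carbamate (trans) | COc1cc(cc(OCc2ccccc2)c1OC)[C@@H]1Cc2cc(OC)c(OC)cc2O[C@H]1NC(=O)OCc1ccccc1 | intermediate
13 | (3S)-3-[3-(benzyloxy)-4,5-dimethoxyphenyl]-6,7-dimethoxy-3,4-dihydro-2H-chromene | COc1cc(cc(OCc2ccccc2)c1OC)[C@H]1COc2cc(OC)c(OC)cc2C1 | intermediate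
14 | 5-[(3S)-6,7-dimethoxy-3,4-dihydro-2H-chromen-3-yl]-2,3-dimethoxyphenol | COc1cc(cc(O)c1OC)[C@H]1COc2cc(OC)c(OC)cc2C1 | intermediate
15 | 5-[(3S)-6,7-dimethoxy-3,4-dihydro-2H-chromen-3-yl]-2,3-dimethoxycyclohexa-2,5-diene-1,4-dione | COC1=C(OC)C(=O)C([C@H]2COc3cc(OC)c(OC)cc3C2)=CC1=O | target

## Step count and least certain steps

Total step count: 8. Longest linear sequence: 7 (steps 2 to 8, from 3); the other branch is step 1.

**Step 5 (key step).** The main risk is insufficient enantiofacial discrimination, because the methide carbon is an unsubstituted CH2 and only the face of the nucleophile is differentiated. Oligomerisation of the quinone methide by a second molecule of the electron-rich phenol and hydrolysis of the enecarbamate by the released water are further risks. The fallback sets out from 2 and 10 and returns at 13, and moves the stereo-determining event to a hydrogenation. The cycloaddition is run with an achiral acid, diphenyl hydrogen phosphate, to give racemic trans-benzyl N-[3-(3-benzyloxy-4,5-dimethoxyphenyl)-6,7-dimethoxychroman-2-yl]carbamate F1. Warming with catalytic p-toluenesulfonic acid in toluene expels benzyl carbamate and gives 3-[3-(benzyloxy)-4,5-dimethoxyphenyl]-6,7-dimethoxy-4H-chromene F2. Asymmetric hydrogenation of this cyclic enol ether with a cationic iridium catalyst, [Ir(cod)(L)][B(C6H3(CF3)2)4] with L a chiral phosphine–oxazoline, under H2 should then set C3 and give 13.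

**Step 6.** Ionisation may occur at the endocyclic O1–C2 bond instead of the C2–N bond; this opens the ring to an N-acyliminium ion, whose reduction would give an open-chain carbamate. Loss of the C3 proton from the oxocarbenium ion followed by reprotonation would erode the configuration, and Friedel–Crafts capture of the cation by an electron-rich ring is also possible. The fallback sets out from 12 and returns at 13. Hydrolysis of the N,O-acetal with dilute HCl in THF gives (3S)-3-[3-(benzyloxy)-4,5-dimethoxyphenyl]-6,7-dimethoxy-3,4-dihydro-2H-chromen-2-ol F3 as a mixture of C2 epimers. Prompt reduction of its open hydroxy-aldehyde form with NaBH4 gives 2-[(2S)-2-(3-benzyloxy-4,5-dimethoxyphenyl)-3-hydroxypropyl]-4,5-dimethoxyphenol F4. Mitsunobu etherification (PPh3, DIAD, THF) then closes O1–C2 at the primary carbon, without touching the stereocentre, to give 13.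

**Step 4.** The isocyanate may be captured by adventitious water to form a urea, the alkenyl isocyanate may isomerise or polymerise on heating, and the enecarbamate may hydrolyse on acidic silica. The fallback sets out from 7 and returns at 10. Bromodecarboxylation of 7 (N-bromosuccinimide, LiOAc cat., MeCN–H2O) gives 1-(benzyloxy)-5-[(E)-2-bromoethenyl]-2,3-dimethoxybenzene F5. Goldberg-type amidation with benzyl carbamate (CuI, N,N'-dimethylethylenediamine, K2CO3, toluene, 80 °C) forms the alkenyl C–N bond with retention of geometry and gives 10.

**Step 8.** Oxygen transfer may be slow or incomplete at the para carbon, which is flanked by a methoxy group and the chromanyl substituent. Ortho-oxidation may compete, and the configuration at C3 may be lost by base once the quinone is present. The fallback sets out from 14 and returns at 15. Elbs persulfate oxidation (K2S2O8, aq. NaOH, 0 °C → rt) gives potassium 2-[(3S)-6,7-dimethoxy-3,4-dihydro-2H-chromen-3-yl]-4-hydroxy-5,6-dimethoxyphenyl sulfate F6. Hydrolysis with warm dilute HCl gives 5-[(3S)-6,7-dimethoxy-3,4-dihydro-2H-chromen-3-yl]-2,3-dimethoxybenzene-1,4-diol F7. Neutral oxidation with Ag2O in ether then gives 15.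

## Further compounds

F1 | step 5 | rac-trans-benzyl N-[3-(3-benzyloxy-4,5-dimethoxyphenyl)-6,7-dimethoxy-3,4-dihydro-2H-chromen-2-yl]carbamate (racemate) | COc1cc(cc(OCc2ccccc2)c1OC)C1Cc2cc(OC)c(OC)cc2OC1NC(=O)OCc1ccccc1
F2 | step 5 | 3-[3-(benzyloxy)-4,5-dimethoxyphenyl]-6,7-dimethoxy-4H-chromene | COc1cc(cc(OCc2ccccc2)c1OC)C1=COc2cc(OC)c(OC)cc2C1
F3 | step 6 | (3S)-3-[3-(benzyloxy)-4,5-dimethoxyphenyl]-6,7-dimethoxy-3,4-dihydro-2H-chromen-2-ol (C2 epimers) | COc1cc(cc(OCc2ccccc2)c1OC)[C@@H]1Cc2cc(OC)c(OC)cc2OC1O
F4 | step 6 | 2-[(2S)-2-(3-benzyloxy-4,5-dimethoxyphenyl)-3-hydroxypropyl]-4,5-dimethoxyphenol | COc1cc(cc(OCc2ccccc2)c1OC)[C@@H](CO)Cc1cc(OC)c(OC)cc1O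
F5 | step 4 | 1-(benzyloxy)-5-[(E)-2-bromoethenyl]-2,3-dimethoxybenzene | COc1cc(/C=C/Br)cc(OCc2ccccc2)c1OC
F6 | step 8 | potassium 2-[(3S)-6,7-dimethoxy-3,4-dihydro-2H-chromen-3-yl]-4-hydroxy-5,6-dimethoxyphenyl sulfate | [K+].COc1c(O)cc([C@H]2COc3cc(OC)c(OC)cc3C2)c(OS(=O)(=O)[O-])c1OC
F7 | step 8 | 5-[(3S)-6,7-dimethoxy-3,4-dihydro-2H-chromen-3-yl]-2,3-dimethoxybenzene-1,4-diol | COc1c(O)cc([C@H]2COc3cc(OC)c(OC)cc3C2)c(O)c1OC
A1 | alternative 1 | 6,7-dimethoxy-2H-chromene | COc1cc2OCC=Cc2cc1OC
A2 | alternative 1 | 2,3-dimethoxy-1,4-benzoquinone | COC1=C(OC)C(=O)C=CC1=O
A3 | alternative 1 | (6aS,11aS)-8-hydroxy-2,3,9,10-tetramethoxypterocarpan (cis) | COc1cc2OC[C@@H]3c4cc(O)c(OC)c(OC)c4O[C@@H]3c2cc1OC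
A4 | alternative 2 | pentacarbonyl[methoxy(1-methoxyethenyl)carbene]chromium | COC(=C)C(OC)=[Cr](=C=O)(=C=O)(=C=O)(=C=O)=C=O
A5 | alternative 2 | tert-butyl({(2S)-2-[3,4-dimethoxy-5-(methoxymethoxy)phenyl]pent-4-yn-1-yl}oxy)dimethylsilane | COCOc1cc(cc(OC)c1OC)[C@@H](CO[Si](C)(C)C(C)(C)C)CC#C
A6 | alternative 2 | 2-{(2S)-3-[(tert-butyldimethylsilyl)oxy]-2-[3,4-dimethoxy-5-(methoxymethoxy)phenyl]propyl}-4,5-dimethoxyphenol | COCOc1cc(cc(OC)c1OC)[C@@H](CO[Si](C)(C)C(C)(C)C)Cc1cc(OC)c(OC)cc1O
A7 | alternative 3 | 2-{2-[3,4-dimethoxy-5-(methoxymethoxy)phenyl]prop-2-en-1-yl}-4,5-dimethoxyphenol | COCOc1cc(cc(OC)c1OC)C(=C)Cc1cc(OC)c(OC)cc1O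
A8 | alternative 3 | (3S)-3-[3,4-dimethoxy-5-(methoxymethoxy)phenyl]-6,7-dimethoxy-3,4-dihydro-2H-chromene | COCOc1cc(cc(OC)c1OC)[C@H]1COc2cc(OC)c(OC)cc2C1
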